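## The problem

The target 36 is an isoflavan: a chroman (rings A and C) that carries at C3 an aryl group (ring B), which is fused across C2′–C3′ to a 2,2-dimethyl-2H-pyran (ring D). C3 is the only stereocentre and has the R configuration. It lies between two methylene groups and an arene, so nothing in the molecule can relay to it; a catalyst or reagent must set it, and it must then survive stages in which it is α to a carbonyl group or allylic. Ring A is a phloroglucinol whose three oxygens end up different (O1 in ring C, a methyl ether at C5, a free hydroxyl at C7), with a prenyl group at C6 between the last two. Ring B is a resorcinol whose oxygens also differ: O2′ is the ring D ether and O4′ is a free phenol. The ortho-prenylphenol closes to a dihydropyran under acid, the 2H-chromene is sensitive to acid, oxidants and light, and the two C=C bonds rule out hydrogenolysis and unselective hydrogenation. Protecting groups are therefore limited to fluoride-labile silyl ethers, and any hydrogenation or photochemical step must be chemoselective or precede ring D. The enabling feature is ring B itself: hydrogen at C3′, C5′ and C6′, oxygen at C2′ and C4′, and the link to C3 at C1′ next to C2′. This is the pattern left when a vinylketene (C2′ with its oxygen, C5′, C6′, C1′) takes up a silyloxyethyne (C3′, C4′ with its oxygen). The two oxygens then emerge as a free hydroxyl and a silyl ether, which is the differentiation ring D needs.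

## Retrosynthesis

**Unmasking.** Target 36 is traced to its bis(silyl ether) 35; only the two O–Si bonds are cut. Keeping O7 and O4′ silylated to the last step means no free ortho-prenylphenol or chromenol is exposed to heat, base or copper, and one fluoride treatment ends the synthesis.

**Ring D.** In 35 the O2′–C(Me)2 bond and the C3′–CH= bond are cut, leading through aryl propargyl ether 31 to phenol 29 and chloroalkyne 30. An oxidative closure of a C3′-prenyl group would also attack the ring A prenyl group, and a prenyl-first route would need a second regiocontrolled prenylation. The propargyl Claisen cascade needs only a free 2′-hydroxyl, a masked 4′-oxygen and hydrogen at C3′; with C1′ substituted, C3′ is the only ortho position open. Phenol 29 is simpler by one ring and must arrive with its two oxygens already differentiated.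

**Ring B (key disconnection).** In 29 the bonds C2′–C3′, C4′–C5′ and C1′–C2′ are cut, giving diazo enone 20 and silyloxyalkyne 24. A cross-coupling at C3–C1′ would need a configurationally defined secondary alkyl metal and a separately differentiated resorcinol. Here C3 is already set, ring B is built on it, and the phenol/silyl ether pattern follows from the mechanism. The forward reaction must be base-free, must keep the E geometry of the C1′=C6′ bond, and must run before the light-sensitive chromene exists. Alkyne 24 goes back to acetylene 21.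

**Diazo enone.** The C=N2 unit of 20 is removed to give methyl enone 18, and the C=C bond of 18 is cut to aldehyde 16 and phosphorane 17. This two-step sequence uses a commercial ylide and a diazo transfer designed for enones, and needs no diazo-bearing phosphonate. The forward steps must not epimerise C3, which is α to the formyl group in 16 and allylic in 18.

**Stereocentre.** Aldehyde 16 comes from alcohol 15 and acid 14 by redox adjustment. In 14 the C3–H and C4–H bonds are removed to give the achiral 2H-chromene-3-carboxylic acid 13. An unsaturated acid is the best-understood substrate class for ruthenium–diphosphine hydrogenation, and carboxylate direction is what spares the prenyl alkene. The achiral precursor is flat and can be assembled by classical condensation chemistry.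

**Ring A substituents.** Acid 13 comes from aldehyde 12 by oxidation; the O–CH3 bond of 12 is cut to phenol 11; the C6–prenyl bond of 11 is cut by a retro-Claisen step to tertiary allyl ether 9. Placing the allyl unit on O5 makes the position of the prenyl group unambiguous (C4a is blocked, so it goes to C6), and the hydroxyl that the rearrangement frees is the one to be methylated. Direct C-prenylation of a phloroglucinol aldehyde would leave two hydroxyls that cannot be told apart reliably.

**Ring C.** In 9 the O1–C2 and C3–C4 bonds are cut, giving salicylaldehyde 5 and acrolein 6. Because 5 has a single free phenol, the annulation can take place only at the oxygen that becomes O1.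

**Phloroglucinol differentiation.** Ether 5 is cut at the O–C(Me)2 bond to diol 2 and carbonate 4, and 2 is cut at the O–Si bond to 2,4,6-trihydroxybenzaldehyde 1. Carbonate 4 comes from alcohol 3. The order (para oxygen silylated first, then one of two equivalent ortho oxygens etherified) uses the symmetry of 1, so each step has one possible site.

## Roads not taken

**Alternative 1:** three-component conjunctive coupling at C3. The cut is C3–C1′ together with C4–C4a. The aryllithium from bromide A3 would add to vinyl boronate A4; the ate complex would react with ring A triflate A2 under Pd(OAc)2 and a chiral ferrocenyl diphosphine, ring B migrating from boron to C3 while palladium delivers ring A to C4, to give boronate A1.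
- Merits: it is the most convergent plan, it sets C3 by ligand control in the bond-forming step, ring D is complete before the coupling, and no light is used. In convergence and longest linear sequence it is better than the chosen route.
- Weak points: triflate A2 is electron-rich and flanked by a methoxy and a silyloxy group, the worst case for oxidative addition and for the palladium-induced metallate shift. A2 also needs the same regiochemical work on the phloroglucinol that the chosen route spends, and A3 needs a regioselective bromination of a chromenol. A1 has boron where C2 must be, so a one-carbon homologation at a crowded secondary boronate, an oxidation, a selective release of O8a from two ring A silyl ethers, and an etherification to close ring C must follow.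
- Set against it: the chosen plan offers a hydrogenation of a simple acid, no hindered cross-coupling, and ring B oxygens that are differentiated by mechanism.

**Alternative 2:** thermal benzannulation that builds ring A. The cut is C6–C7, C4a–C5 and C7–C8. Heating cyclobutenone A6 with alkynyl ether A7 would give a vinylketene, [2+2] addition, 4π opening and 6π closure, delivering phenol A5 with ring C still open.
- Merits: the whole substitution pattern of ring A (methoxy at C5, prenyl at C6, free hydroxyl at C7) appears regiospecifically in one thermal step. In this respect it is better than the chosen route, which spends steps 1 to 6 on differentiating the phloroglucinol.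
- Weak points: A6 is a moisture-sensitive vinylogous silyl ester that must already carry ring B, ring D and the stereocentre, so C3 has to be set earlier on an open chain and ring B has to be differentiated by other means. A7 has a methylene group that is both propargylic and allylic and is prone to isomerisation. After the annulation, two of three silyl ethers must be removed selectively and ring C closed by etherification in the presence of the free C7 phenol.
- Set against it: the chosen plan has cheaper starting materials, a late and short use of its sensitive partner, and ring C formed in one classical step.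

**Alternative 3:** polyketide-style Dieckmann closure of ring A. The cut is C5–C6. Two equivalents of a lithium amide would convert keto ester A9 into a dianion whose C6 enolate attacks the C5 ester, and enolisation would give the aromatic diol A8.
- Merits: no photochemistry, the prenyl position is fixed by the chain, and ring C with the stereocentre is in place before ring A.
- Weak points: A8 is a 5,7-diol, and the 5-hydroxyl to be methylated is the more hindered one, so a protect–methylate–deprotect detour is needed. The dianion can also acylate on oxygen. A9 is a long open-chain compound whose synthesis again needs C3 and the finished ring B/D unit first.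
- Comparison: the chosen plan differentiates the ring A oxygens by the order of events and avoids strongly basic steps once C3 exists. Alternative 3 has the advantage only in avoiding light.

Key step: step 14

## Route

Assumption (step 8): the facial sense of Ru(OAc)2(BINAP) with acid 13 is taken to follow that of simple (E)-2,3-disubstituted acrylic acids, which points to the (R)-ligand for the (S)-acid. If the opposite sense is found, the (S)-ligand is used and nothing else changes.

Step 1
Reactants: 1 2,4,6-trihydroxybenzaldehyde
Product: 2 2,6-dihydroxy-4-(triisopropylsilyloxy)benzaldehyde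
Conditions: i-Pr3SiCl (1.05 equiv), imidazole, DMF, 0 °C
Reagents that add atoms: triisopropylsilyl chloride, CC(C)[Si](Cl)(C(C)C)C(C)C
Why: Phenol O-silylation; the 4-hydroxyl is the most acidic and the only one not flanked by the formyl group, so one equivalent of the bulky chloride should silylate it selectively.

Step 2
Reactants: 3 2-methylbut-3-en-2-ol
Product: 4 tert-butyl 2-methylbut-3-en-2-yl carbonate
Conditions: n-BuLi, THF, −78 °C; Boc2O, −78 → 25 °C
Reagents that add atoms: di-tert-butyl dicarbonate, CC(C)(C)OC(=O)OC(=O)OC(C)(C)C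
Why: Acylation of a lithium alkoxide with Boc2O; the product is the usual tert-prenyl donor for Tsuji–Trost etherification.

Step 3
Reactants: 2 2,6-dihydroxy-4-(triisopropylsilyloxy)benzaldehyde; 4 tert-butyl 2-methylbut-3-en-2-yl carbonate
Product: 5 2-hydroxy-6-[(2-methylbut-3-en-2-yl)oxy]-4-(triisopropylsilyloxy)benzaldehyde
Conditions: Pd(PPh3)4 (5 mol%), THF, 0 → 25 °C
Reagents that add atoms: none
Why: Tsuji–Trost O-allylation; ionisation of 4 gives a 1,1-dimethylallylpalladium ion pair, its tert-butoxide deprotonates the phenol, and the phenoxide attacks the more substituted terminus under kinetic control; after one etherification the remaining hydroxyl is held in the chelate with the formyl group, which should stop a second alkylation.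

Step 4
Reactants: 5 2-hydroxy-6-[(2-methylbut-3-en-2-yl)oxy]-4-(triisopropylsilyloxy)benzaldehyde; 6 acrolein
Product: 9 5-[(2-methylbut-3-en-2-yl)oxy]-7-(triisopropylsilyloxy)-2H-chromene-3-carbaldehyde, via oxa-Michael adduct 7 (not isolated), via aldol 8 (not isolated)
Conditions: acrolein (3 equiv), K2CO3 (0.5 equiv), 1,4-dioxane, 60 °C
Reagents that add atoms: none
Why: Oxa-Michael addition of the only free phenoxide to acrolein, then intramolecular aldol condensation onto the aryl aldehyde (the standard salicylaldehyde-to-2H-chromene-3-carbaldehyde annulation); the temperature is held below the onset of the Claisen rearrangement of the tertiary allyl ether.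

Step 5
Reactants: 9 5-[(2-methylbut-3-en-2-yl)oxy]-7-(triisopropylsilyloxy)-2H-chromene-3-carbaldehyde
Product: 11 5-hydroxy-6-(3-methylbut-2-en-1-yl)-7-(triisopropylsilyloxy)-2H-chromene-3-carbaldehyde, via ortho-dienone 10 (not isolated)
Conditions: PhNEt2, 120 °C
Reagents that add atoms: none
Why: Aromatic Claisen rearrangement ([3,3]); C4a is blocked, so the allyl unit is delivered with inversion to C6 as a 3-methylbut-2-enyl group, and the basic solvent should speed enolisation of the dienone ahead of a Cope shift to C8.

Step 6
Reactants: 11 5-hydroxy-6-(3-methylbut-2-en-1-yl)-7-(triisopropylsilyloxy)-2H-chromene-3-carbaldehyde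
Product: 12 5-methoxy-6-(3-methylbut-2-en-1-yl)-7-(triisopropylsilyloxy)-2H-chromene-3-carbaldehyde
Conditions: MeI, K2CO3, acetone, 40 °C
Reagents that add atoms: iodomethane, CI
Why: Williamson methylation of the only free phenol; the mild carbonate base should leave the enal and the aryl silyl ether intact.

Step 7
Reactants: 12 5-methoxy-6-(3-methylbut-2-en-1-yl)-7-(triisopropylsilyloxy)-2H-chromene-3-carbaldehyde
Product: 13 5-methoxy-6-(3-methylbut-2-en-1-yl)-7-(triisopropylsilyloxy)-2H-chromene-3-carboxylic acid
Conditions: NaClO2, NaH2PO4, 2-methylbut-2-ene (excess), t-BuOH/H2O, 0 → 25 °C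
Reagents that add atoms: sodium chlorite, [Na+].[O-]Cl=O
Why: Pinnick oxidation, selective for the aldehyde; the excess alkene scavenger should take up hypochlorous acid before it reaches the prenyl group or C8 of the electron-rich ring.

Step 8
Reactants: 13 5-methoxy-6-(3-methylbut-2-en-1-yl)-7-(triisopropylsilyloxy)-2H-chromene-3-carboxylic acid
Product: 14 (S)-5-methoxy-6-(3-methylbut-2-en-1-yl)-7-(triisopropylsilyloxy)chromane-3-carboxylic acid
Conditions: Ru(OAc)2[(R)-BINAP] (1 mol%), H2 (10 atm), MeOH, 30 °C
Reagents that add atoms: none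
Why: Noyori asymmetric hydrogenation of an α,β-unsaturated acid; the substrate binds as a ruthenium carboxylate, so only the conjugated C3=C4 bond should be reduced and the isolated prenyl alkene left, and the chiral diphosphine selects the face at C3 (catalyst control).

Step 9
Reactants: 14 (S)-5-methoxy-6-(3-methylbut-2-en-1-yl)-7-(triisopropylsilyloxy)chromane-3-carboxylic acid
Product: 15 (R)-[5-methoxy-6-(3-methylbut-2-en-1-yl)-7-(triisopropylsilyloxy)chroman-3-yl]methanol
Conditions: LiAlH4, THF, 0 °C
Reagents that add atoms: none
Why: Hydride reduction of the carboxylic acid; the carboxylate is not enolised, so C3 is safe, and the aryl triisopropylsilyl ether should tolerate LiAlH4 at 0 °C (the descriptor changes only because of priority rules).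

Step 10
Reactants: 15 (R)-[5-methoxy-6-(3-methylbut-2-en-1-yl)-7-(triisopropylsilyloxy)chroman-3-yl]methanol
Product: 16 (S)-5-methoxy-6-(3-methylbut-2-en-1-yl)-7-(triisopropylsilyloxy)chromane-3-carbaldehyde
Conditions: Dess–Martin periodinane, NaHCO3, CH2Cl2, 0 → 25 °C
Reagents that add atoms: none
Why: Dess–Martin oxidation under buffered, non-basic conditions should give the α-branched aldehyde without epimerisation; it is used at once.

Step 11
Reactants: 16 (S)-5-methoxy-6-(3-methylbut-2-en-1-yl)-7-(triisopropylsilyloxy)chromane-3-carbaldehyde; 17 1-(triphenylphosphoranylidene)propan-2-one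
Product: 18 (R,E)-4-[5-methoxy-6-(3-methylbut-2-en-1-yl)-7-(triisopropylsilyloxy)chroman-3-yl]but-3-en-2-one
Conditions: toluene, 50 °C
Reagents that add atoms: none
Why: Wittig olefination with a stabilised acyl ylide should give the (E)-enone; no external base is present, so neither epimerisation at C3 nor β-elimination of the aryloxide is expected.

Step 12
Reactants: 18 (R,E)-4-[5-methoxy-6-(3-methylbut-2-en-1-yl)-7-(triisopropylsilyloxy)chroman-3-yl]but-3-en-2-one
Product: 20 (R,E)-1-diazo-4-[5-methoxy-6-(3-methylbut-2-en-1-yl)-7-(triisopropylsilyloxy)chroman-3-yl]but-3-en-2-one, via trifluoroacetyl diketone 19 (not isolated)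
Conditions: LiN(SiMe3)2, THF, −78 °C; CF3CO2CH2CF3, −78 °C; then MsN3, Et3N, H2O, MeCN, 25 °C
Reagents that add atoms: methanesulfonyl azide, CS(=O)(=O)N=[N+]=[N-]
Why: Detrifluoroacetylative diazo transfer; kinetic deprotonation at the methyl group (not at the γ-position C3) and Claisen acylation activate the α′-carbon, and mesyl azide with triethylamine then transfers the diazo group with loss of the trifluoroacetyl unit.

Step 13
Reactants: 21 acetylene
Product: 24 (triisopropylsilyloxy)ethyne, via lithium acetylide 22 (not isolated), via lithium ethynolate 23 (not isolated)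
Conditions: HC≡CH (excess), n-BuLi, THF, −78 °C; t-BuOOLi (from t-BuOOH, LiN(SiMe3)2), −78 → −20 °C; i-Pr3SiOTf, −78 → 0 °C
Reagents that add atoms: tert-butyl hydroperoxide, CC(C)(C)OO; triisopropylsilyl trifluoromethanesulfonate, CC(C)[Si](OS(=O)(=O)C(F)(F)F)(C(C)C)C(C)C
Why: Electrophilic oxygenation of a lithium acetylide by lithium tert-butyl peroxide gives the ynolate, and the bulky, hard silyl triflate should silylate on oxygen; this is the usual two-stage route from terminal alkynes to 1-silyloxyalkynes, applied here to acetylene itself with excess acetylene to hold back disproportionation of the acetylide.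

Step 14
Reactants: 20 (R,E)-1-diazo-4-[5-methoxy-6-(3-methylbut-2-en-1-yl)-7-(triisopropylsilyloxy)chroman-3-yl]but-3-en-2-one; 24 (triisopropylsilyloxy)ethyne
Product: 29 2-[(R)-5-methoxy-6-(3-methylbut-2-en-1-yl)-7-(triisopropylsilyloxy)chroman-3-yl]-5-(triisopropylsilyloxy)phenol, via vinylketene 25 (not isolated), via cyclobutenone 26 (not isolated), via dienylketene 27 (not isolated), via cyclohexadienone 28 (not isolated)
Conditions: 24 (2 equiv), hν (300 nm), ClCH2CH2Cl, 25 °C; then 80 °C
Reagents that add atoms: none
Why: Irradiation expels N2 from 20 and the alkenyl group migrates (photochemical Wolff rearrangement) to give vinylketene 25. The unsubstituted, nucleophilic carbon of 24 then bonds to the ketene carbonyl carbon and the oxygen-bearing carbon to the ketene α-carbon ([2+2]; C2′–C3′ and C4′–C5′), giving cyclobutenone 26. Light or heat opens 26 by reversible 4π electrocyclic cleavage to dienylketene 27, and the rotamer with the alkenyl arm turned inward closes ring B by 6π disrotatory electrocyclisation (C1′–C2′) to 28, which tautomerises to phenol 29. The closest known reaction is the second-generation Danheiser benzannulation of unsaturated α-diazo ketones with silyloxyalkynes, which gives resorcinol monosilyl ethers. No lasting stereocentre is created (the sp3 carbons of 26 and 28 are lost on aromatisation), and C3 is a spectator that no base is present to epimerise. The step needs regioselectivity (free hydroxyl at C2′ next to C1′, silyl ether at C4′), and the polarisation of the ynol ether secures it. It also needs the ketene to meet the alkyne before the prenyl alkene or a second ketene, which the excess of the electron-rich alkyne should ensure, and the E geometry of the C1′=C6′ bond keeps the C3 hydrogen out of reach of the ketene, so the 1,5-hydrogen shift open to a Z-alkylvinylketene is closed. The light-sensitive 2H-chromene does not yet exist at this stage.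

Step 15
Reactants: 29 2-[(R)-5-methoxy-6-(3-methylbut-2-en-1-yl)-7-(triisopropylsilyloxy)chroman-3-yl]-5-(triisopropylsilyloxy)phenol; 30 3-chloro-3-methylbut-1-yne
Product: 31 triisopropyl{[(R)-5-methoxy-6-(3-methylbut-2-en-1-yl)-3-[2-[(2-methylbut-3-yn-2-yl)oxy]-4-(triisopropylsilyloxy)phenyl]chroman-7-yl]oxy}silane
Conditions: CuCl2·2H2O (1 mol%), DBU, MeCN, 0 °C
Reagents that add atoms: none
Why: Copper-catalysed propargylic etherification; the tertiary propargylic chloride ionises through a copper acetylide and the phenoxide adds at the tertiary carbon; only O2′ is free, O4′ and O7 being silylated.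

Step 16
Reactants: 31 triisopropyl{[(R)-5-methoxy-6-(3-methylbut-2-en-1-yl)-3-[2-[(2-methylbut-3-yn-2-yl)oxy]-4-(triisopropylsilyloxy)phenyl]chroman-7-yl]oxy}silane
Product: 35 (R)-8-[5-methoxy-6-(3-methylbut-2-en-1-yl)-7-(triisopropylsilyloxy)chroman-3-yl]-2,2-dimethyl-5-(triisopropylsilyloxy)-2H-chromene, via allenyl dienone 32 (not isolated), via allenylphenol 33 (not isolated), via quinone methide 34 (not isolated)
Conditions: o-xylene, 140 °C
Reagents that add atoms: none
Why: Aromatic propargyl Claisen cascade; [3,3] shift to C3′ (C1′ is blocked), enolisation, 1,5-hydrogen shift and oxa-6π electrocyclisation close ring D; no acid, base or metal is involved, so the prenyl group, the silyl ethers and C3 should be untouched.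

Step 17
Reactants: 35 (R)-8-[5-methoxy-6-(3-methylbut-2-en-1-yl)-7-(triisopropylsilyloxy)chroman-3-yl]-2,2-dimethyl-5-(triisopropylsilyloxy)-2H-chromene
Product: 36 (R)-8-[7-hydroxy-5-methoxy-6-(3-methylbut-2-en-1-yl)chroman-3-yl]-2,2-dimethyl-2H-chromen-5-ol
Conditions: Bu4NF, THF, 0 °C; aqueous NH4Cl
Reagents that add atoms: none
Why: Fluoride cleavage of both aryl silyl ethers; the conditions should leave the prenyl group, the 2H-chromene and the benzylic stereocentre alone.

## Compound list

1 | 2,4,6-trihydroxybenzaldehyde | O=Cc1c(O)cc(O)cc1O | starting material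
2 | 2,6-dihydroxy-4-(triisopropylsilyloxy)benzaldehyde | O=Cc1c(O)cc(O[Si](C(C)C)(C(C)C)C(C)C)cc1O | intermediate
3 | 2-methylbut-3-en-2-ol | CC(C)(O)C=C | starting material
4 | tert-butyl 2-methylbut-3-en-2-yl carbonate | CC(C)(C)OC(=O)OC(C)(C)C=C | intermediate
5 | 2-hydroxy-6-[(2-methylbut-3-en-2-yl)oxy]-4-(triisopropylsilyloxy)benzaldehyde | O=Cc1c(O)cc(O[Si](C(C)C)(C(C)C)C(C)C)cc1OC(C)(C)C=C | intermediate
6 | acrolein | C=CC=O | starting material
7 | 2-[(2-methylbut-3-en-2-yl)oxy]-6-(3-oxopropoxy)-4-(triisopropylsilyloxy)benzaldehyde | O=CCCOc1cc(O[Si](C(C)C)(C(C)C)C(C)C)cc(OC(C)(C)C=C)c1C=O | intermediate (not isolated)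
8 | 4-hydroxy-5-[(2-methylbut-3-en-2-yl)oxy]-7-(triisopropylsilyloxy)chromane-3-carbaldehyde (mixture of diastereomers) | O=CC1COc2cc(O[Si](C(C)C)(C(C)C)C(C)C)cc(OC(C)(C)C=C)c2C1O | intermediate (not isolated)
9 | 5-[(2-methylbut-3-en-2-yl)oxy]-7-(triisopropylsilyloxy)-2H-chromene-3-carbaldehyde | O=CC1=Cc2c(OC(C)(C)C=C)cc(O[Si](C(C)C)(C(C)C)C(C)C)cc2OC1 | intermediate
10 | 6-(3-methylbut-2-en-1-yl)-5-oxo-7-(triisopropylsilyloxy)-5,6-dihydro-2H-chromene-3-carbaldehyde (racemic at C6) | O=CC1=CC2=C(C=C(O[Si](C(C)C)(C(C)C)C(C)C)C(CC=C(C)C)C2=O)OC1 | intermediate (not isolated)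
11 | 5-hydroxy-6-(3-methylbut-2-en-1-yl)-7-(triisopropylsilyloxy)-2H-chromene-3-carbaldehyde | O=CC1=Cc2c(O)c(CC=C(C)C)c(O[Si](C(C)C)(C(C)C)C(C)C)cc2OC1 | intermediate
12 | 5-methoxy-6-(3-methylbut-2-en-1-yl)-7-(triisopropylsilyloxy)-2H-chromene-3-carbaldehyde | O=CC1=Cc2c(OC)c(CC=C(C)C)c(O[Si](C(C)C)(C(C)C)C(C)C)cc2OC1 | intermediate
13 | 5-methoxy-6-(3-methylbut-2-en-1-yl)-7-(triisopropylsilyloxy)-2H-chromene-3-carboxylic acid | OC(=O)C1=Cc2c(OC)c(CC=C(C)C)c(O[Si](C(C)C)(C(C)C)C(C)C)cc2OC1 | intermediate
14 | (S)-5-methoxy-6-(3-methylbut-2-en-1-yl)-7-(triisopropylsilyloxy)chromane-3-carboxylic acid | OC(=O)[C@@H]1COc2cc(O[Si](C(C)C)(C(C)C)C(C)C)c(CC=C(C)C)c(OC)c2C1 | intermediate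
15 | (R)-[5-methoxy-6-(3-methylbut-2-en-1-yl)-7-(triisopropylsilyloxy)chroman-3-yl]methanol | OC[C@@H]1COc2cc(O[Si](C(C)C)(C(C)C)C(C)C)c(CC=C(C)C)c(OC)c2C1 | intermediate
16 | (S)-5-methoxy-6-(3-methylbut-2-en-1-yl)-7-(triisopropylsilyloxy)chromane-3-carbaldehyde | O=C[C@@H]1COc2cc(O[Si](C(C)C)(C(C)C)C(C)C)c(CC=C(C)C)c(OC)c2C1 | intermediate
17 | 1-(triphenylphosphoranylidene)propan-2-one | CC(=O)C=P(c1ccccc1)(c1ccccc1)c1ccccc1 | starting material
18 | (R,E)-4-[5-methoxy-6-(3-methylbut-2-en-1-yl)-7-(triisopropylsilyloxy)chroman-3-yl]but-3-en-2-one | CC(=O)/C=C/[C@@H]1COc2cc(O[Si](C(C)C)(C(C)C)C(C)C)c(CC=C(C)C)c(OC)c2C1 | intermediate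
19 | (R,E)-1,1,1-trifluoro-6-[5-methoxy-6-(3-methylbut-2-en-1-yl)-7-(triisopropylsilyloxy)chroman-3-yl]hex-5-ene-2,4-dione | FC(F)(F)C(=O)CC(=O)/C=C/[C@@H]1COc2cc(O[Si](C(C)C)(C(C)C)C(C)C)c(CC=C(C)C)c(OC)c2C1 | intermediate (not isolated)
20 | (R,E)-1-diazo-4-[5-methoxy-6-(3-methylbut-2-en-1-yl)-7-(triisopropylsilyloxy)chroman-3-yl]but-3-en-2-one | [N-]=[N+]=CC(=O)/C=C/[C@@H]1COc2cc(O[Si](C(C)C)(C(C)C)C(C)C)c(CC=C(C)C)c(OC)c2C1 | intermediate
21 | acetylene | C#C | starting material
22 | lithium acetylide | [Li+].[C-]#C | intermediate (not isolated)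
23 | lithium ethynolate | [Li+].[O-]C#C | intermediate (not isolated)
24 | (triisopropylsilyloxy)ethyne | C#CO[Si](C(C)C)(C(C)C)C(C)C | intermediate
25 | (R,E)-4-[5-methoxy-6-(3-methylbut-2-en-1-yl)-7-(triisopropylsilyloxy)chroman-3-yl]buta-1,3-dien-1-one | O=C=C/C=C/[C@@H]1COc2cc(O[Si](C(C)C)(C(C)C)C(C)C)c(CC=C(C)C)c(OC)c2C1 | intermediate (not isolated)
26 | 4-{(E)-2-[(R)-5-methoxy-6-(3-methylbut-2-en-1-yl)-7-(triisopropylsilyloxy)chroman-3-yl]ethenyl}-3-(triisopropylsilyloxy)cyclobut-2-en-1-one (both epimers at the ring carbon) | O=C1C=C(O[Si](C(C)C)(C(C)C)C(C)C)C1/C=C/[C@@H]1COc2cc(O[Si](C(C)C)(C(C)C)C(C)C)c(CC=C(C)C)c(OC)c2C1 | intermediate (not isolated)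
27 | (3E,5E)-6-[(R)-5-methoxy-6-(3-methylbut-2-en-1-yl)-7-(triisopropylsilyloxy)chroman-3-yl]-3-(triisopropylsilyloxy)hexa-1,3,5-trien-1-one | O=C=C/C(O[Si](C(C)C)(C(C)C)C(C)C)=C\C=C\[C@@H]1COc2cc(O[Si](C(C)C)(C(C)C)C(C)C)c(CC=C(C)C)c(OC)c2C1 | intermediate (not isolated)
28 | 6-[(R)-5-methoxy-6-(3-methylbut-2-en-1-yl)-7-(triisopropylsilyloxy)chroman-3-yl]-3-(triisopropylsilyloxy)cyclohexa-2,4-dien-1-one (both epimers at the ring carbon) | O=C1C=C(O[Si](C(C)C)(C(C)C)C(C)C)C=CC1[C@@H]1COc2cc(O[Si](C(C)C)(C(C)C)C(C)C)c(CC=C(C)C)c(OC)c2C1 | intermediate (not isolated)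
29 | 2-[(R)-5-methoxy-6-(3-methylbut-2-en-1-yl)-7-(triisopropylsilyloxy)chroman-3-yl]-5-(triisopropylsilyloxy)phenol | Oc1cc(O[Si](C(C)C)(C(C)C)C(C)C)ccc1[C@@H]1COc2cc(O[Si](C(C)C)(C(C)C)C(C)C)c(CC=C(C)C)c(OC)c2C1 | intermediate
30 | 3-chloro-3-methylbut-1-yne | C#CC(C)(C)Cl | starting material
31 | triisopropyl{[(R)-5-methoxy-6-(3-methylbut-2-en-1-yl)-3-[2-[(2-methylbut-3-yn-2-yl)oxy]-4-(triisopropylsilyloxy)phenyl]chroman-7-yl]oxy}silane | C#CC(C)(C)Oc1cc(O[Si](C(C)C)(C(C)C)C(C)C)ccc1[C@@H]1COc2cc(O[Si](C(C)C)(C(C)C)C(C)C)c(CC=C(C)C)c(OC)c2C1 | intermediate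
32 | 2-[(R)-5-methoxy-6-(3-methylbut-2-en-1-yl)-7-(triisopropylsilyloxy)chroman-3-yl]-6-(3-methylbuta-1,2-dien-1-yl)-5-(triisopropylsilyloxy)cyclohexa-2,4-dien-1-one (both epimers at C6 of the dienone) | O=C1C(C=C=C(C)C)C(O[Si](C(C)C)(C(C)C)C(C)C)=CC=C1[C@@H]1COc2cc(O[Si](C(C)C)(C(C)C)C(C)C)c(CC=C(C)C)c(OC)c2C1 | intermediate (not isolated)
33 | 6-[(R)-5-methoxy-6-(3-methylbut-2-en-1-yl)-7-(triisopropylsilyloxy)chroman-3-yl]-2-(3-methylbuta-1,2-dien-1-yl)-3-(triisopropylsilyloxy)phenol | Oc1c(C=C=C(C)C)c(O[Si](C(C)C)(C(C)C)C(C)C)ccc1[C@@H]1COc2cc(O[Si](C(C)C)(C(C)C)C(C)C)c(CC=C(C)C)c(OC)c2C1 | intermediate (not isolated)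
34 | (6Z)-2-[(R)-5-methoxy-6-(3-methylbut-2-en-1-yl)-7-(triisopropylsilyloxy)chroman-3-yl]-6-(3-methylbut-2-en-1-ylidene)-5-(triisopropylsilyloxy)cyclohexa-2,4-dien-1-one | O=C1/C(=C\C=C(C)C)C(O[Si](C(C)C)(C(C)C)C(C)C)=CC=C1[C@@H]1COc2cc(O[Si](C(C)C)(C(C)C)C(C)C)c(CC=C(C)C)c(OC)c2C1 | intermediate (not isolated)
35 | (R)-8-[5-methoxy-6-(3-methylbut-2-en-1-yl)-7-(triisopropylsilyloxy)chroman-3-yl]-2,2-dimethyl-5-(triisopropylsilyloxy)-2H-chromene | COc1c(CC=C(C)C)c(O[Si](C(C)C)(C(C)C)C(C)C)cc2c1C[C@H](c1ccc(O[Si](C(C)C)(C(C)C)C(C)C)c3c1OC(C)(C)C=C3)CO2 | intermediate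
36 | (R)-8-[7-hydroxy-5-methoxy-6-(3-methylbut-2-en-1-yl)chroman-3-yl]-2,2-dimethyl-2H-chromen-5-ol | COc1c(CC=C(C)C)c(O)cc2c1C[C@H](c1ccc(O)c3c1OC(C)(C)C=C3)CO2 | target

## Step count and least certain steps

Total: 17 steps. Longest linear sequence: 15 steps (1, 3 to 12, 14 to 17); steps 2 and 13 prepare carbonate 4 and alkyne 24. The least certain steps are listed in route order; step 14 is the key step.

**Step 3.** The phenoxide may attack the unsubstituted allyl terminus or a ring carbon, or the kinetic tertiary ether may re-ionise and equilibrate to the primary prenyl ether, which would later rearrange to the wrong (reverse-prenyl) group. Fallback: diol 2 is etherified with chloroalkyne 30 (CuCl2·2H2O, DBU, MeCN, 0 °C), where only attack at the tertiary carbon is possible, to give 2-hydroxy-6-[(2-methylbut-3-yn-2-yl)oxy]-4-(triisopropylsilyloxy)benzaldehyde F1. Semi-hydrogenation of the alkyne (H2, Pd/CaCO3 poisoned with Pb(OAc)2, quinoline, EtOAc) then gives 5. The fallback sets out from 2 and comes back at 5.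

**Step 4.** The tertiary allyl ether may rearrange prematurely under the warm basic conditions, which would free a second phenol and scramble the regiochemistry of the annulation; the oxa-Michael addition of a hindered, hydrogen-bonded phenol may also be slow at the low temperature this imposes. Fallback: the thermally more robust propargyl ether F1 (reached from 2 as under step 3) is annulated with acrolein 6 at full temperature (K2CO3, 1,4-dioxane, 100 °C) to give 5-[(2-methylbut-3-yn-2-yl)oxy]-7-(triisopropylsilyloxy)-2H-chromene-3-carbaldehyde F2. Semi-hydrogenation over the same poisoned palladium catalyst, which should leave the conjugated trisubstituted alkene alone, gives 9. The fallback sets out from 2 by way of F1 and comes back at 9.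

**Step 8.** Facial discrimination may be insufficient or of the wrong sense, because a β-aryl α-(aryloxymethyl)acrylic acid is a less studied substrate type than the simple acids on which the selectivity model rests; over long reaction times the prenyl group may also be partly saturated. Fallback: acid 14 of whatever enantiomeric purity is coupled with (S)-4-benzyloxazolidin-2-one (pivaloyl chloride, Et3N, LiCl, THF), and the diastereomeric imides are separated by chromatography. The required isomer is (S)-4-benzyl-3-[(S)-5-methoxy-6-(3-methylbut-2-en-1-yl)-7-(triisopropylsilyloxy)chromane-3-carbonyl]oxazolidin-2-one F3. Reductive removal of the auxiliary with LiBH4 (THF, H2O, 0 °C) gives alcohol 15 directly. The fallback sets out from 14 and comes back at 15, replacing step 9.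

**Step 13.** The parent acetylide may disproportionate before it is oxygenated, and the unhindered ynolate carbon may be silylated in place of oxygen, giving a silylketene. Fallback: ethynyltrimethylsilane (commercial) replaces 21; its lithium acetylide is stable and blocked at carbon. The same oxygenation and silylation give triisopropyl{[(trimethylsilyl)ethynyl]oxy}silane F4, and the alkynyl C–Si bond is then cleaved with K2CO3 in MeOH at 0 °C to give 24. The fallback sets out in place of 21 and comes back at 24.

**Step 14 (key step).** The terminal silyloxyalkyne is the least hindered but also the least robust member of its class. It may isomerise to a silylketene on heating, or its union with the vinylketene may be too slow to outrun ketene dimerisation and photochemical E/Z isomerisation of the enone, after which a Z-vinylketene would be lost by 1,5-hydrogen shift from C3. Fallback: diazo enone 20 is irradiated and heated under the same regime with the C-silylated alkyne F4 (made as under step 13), which cannot isomerise and whose silicon stabilises the developing positive charge in the [2+2] step. This gives 2-[(R)-5-methoxy-6-(3-methylbut-2-en-1-yl)-7-(triisopropylsilyloxy)chroman-3-yl]-5-(triisopropylsilyloxy)-6-(trimethylsilyl)phenol F5. Ipso-protodesilylation at C3′, the most nucleophilic ring position, with CF3CO2H (1 equiv, CH2Cl2, 0 °C) gives 29. The fallback sets out from 20 and comes back at 29.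

## Further compounds

F1 | step 3 | 2-hydroxy-6-[(2-methylbut-3-yn-2-yl)oxy]-4-(triisopropylsilyloxy)benzaldehyde | O=Cc1c(O)cc(O[Si](C(C)C)(C(C)C)C(C)C)cc1OC(C)(C)C#C
F2 | step 4 | 5-[(2-methylbut-3-yn-2-yl)oxy]-7-(triisopropylsilyloxy)-2H-chromene-3-carbaldehyde | O=CC1=Cc2c(OC(C)(C)C#C)cc(O[Si](C(C)C)(C(C)C)C(C)C)cc2OC1
F3 | step 8 | (S)-4-benzyl-3-[(S)-5-methoxy-6-(3-methylbut-2-en-1-yl)-7-(triisopropylsilyloxy)chromane-3-carbonyl]oxazolidin-2-one | O=C([C@@H]1COc2cc(O[Si](C(C)C)(C(C)C)C(C)C)c(CC=C(C)C)c(OC)c2C1)N1[C@@H](Cc2ccccc2)COC1=O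
F4 | step 13 | triisopropyl{[(trimethylsilyl)ethynyl]oxy}silane | C[Si](C)(C)C#CO[Si](C(C)C)(C(C)C)C(C)C
F5 | step 14 | 2-[(R)-5-methoxy-6-(3-methylbut-2-en-1-yl)-7-(triisopropylsilyloxy)chroman-3-yl]-5-(triisopropylsilyloxy)-6-(trimethylsilyl)phenol | Oc1c([Si](C)(C)C)c(O[Si](C(C)C)(C(C)C)C(C)C)ccc1[C@@H]1COc2cc(O[Si](C(C)C)(C(C)C)C(C)C)c(CC=C(C)C)c(OC)c2C1
A1 | alternative 1 | (R)-2-{1-[2,2-dimethyl-5-(triisopropylsilyloxy)-2H-chromen-8-yl]-2-[2-methoxy-3-(3-methylbut-2-en-1-yl)-4,6-bis(triisopropylsilyloxy)phenyl]ethyl}-4,4,5,5-tetramethyl-1,3,2-dioxaborolane | COc1c(CC=C(C)C)c(O[Si](C(C)C)(C(C)C)C(C)C)cc(O[Si](C(C)C)(C(C)C)C(C)C)c1C[C@H](c1ccc(O[Si](C(C)C)(C(C)C)C(C)C)c2c1OC(C)(C)C=C2)B1OC(C)(C)C(C)(C)O1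
A2 | alternative 1 | 2-methoxy-3-(3-methylbut-2-en-1-yl)-4,6-bis(triisopropylsilyloxy)phenyl trifluoromethanesulfonate | COc1c(CC=C(C)C)c(O[Si](C(C)C)(C(C)C)C(C)C)cc(O[Si](C(C)C)(C(C)C)C(C)C)c1OS(=O)(=O)C(F)(F)F
A3 | alternative 1 | 8-bromo-2,2-dimethyl-5-(triisopropylsilyloxy)-2H-chromene | Brc1ccc(O[Si](C(C)C)(C(C)C)C(C)C)c2c1OC(C)(C)C=C2
A4 | alternative 1 | 4,4,5,5-tetramethyl-2-vinyl-1,3,2-dioxaborolane | C=CB1OC(C)(C)C(C)(C)O1
A5 | alternative 2 | 4-{(R)-2-[2,2-dimethyl-5-(triisopropylsilyloxy)-2H-chromen-8-yl]-3-(triisopropylsilyloxy)propyl}-3-methoxy-2-(3-methylbut-2-en-1-yl)-5-(triisopropylsilyloxy)phenol | COc1c(CC=C(C)C)c(O)cc(O[Si](C(C)C)(C(C)C)C(C)C)c1C[C@H](c1ccc(O[Si](C(C)C)(C(C)C)C(C)C)c2c1OC(C)(C)C=C2)CO[Si](C(C)C)(C(C)C)C(C)C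
A6 | alternative 2 | 2-{(R)-2-[2,2-dimethyl-5-(triisopropylsilyloxy)-2H-chromen-8-yl]-3-(triisopropylsilyloxy)propyl}-3-(triisopropylsilyloxy)cyclobut-2-en-1-one | O=C1CC(O[Si](C(C)C)(C(C)C)C(C)C)=C1C[C@H](c1ccc(O[Si](C(C)C)(C(C)C)C(C)C)c2c1OC(C)(C)C=C2)CO[Si](C(C)C)(C(C)C)C(C)C
A7 | alternative 2 | 1-methoxy-5-methylhex-4-en-1-yne | COC#CCC=C(C)C
A8 | alternative 3 | (R)-3-[2,2-dimethyl-5-(triisopropylsilyloxy)-2H-chromen-8-yl]-6-(3-methylbut-2-en-1-yl)chromane-5,7-diol | Oc1c(CC=C(C)C)c(O)cc2c1C[C@H](c1ccc(O[Si](C(C)C)(C(C)C)C(C)C)c3c1OC(C)(C)C=C3)CO2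
A9 | alternative 3 | methyl (R)-3-[2,2-dimethyl-5-(triisopropylsilyloxy)-2H-chromen-8-yl]-6-(6-methyl-2-oxohept-5-en-1-yl)-3,4-dihydro-2H-pyran-5-carboxylate | COC(=O)C1=C(CC(=O)CCC=C(C)C)OC[C@@H](c2ccc(O[Si](C(C)C)(C(C)C)C(C)C)c3c2OC(C)(C)C=C3)C1
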